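All runs are calculated with made-up constants; the scatter is artificial.

Thursday's run still held 42.5 % of its starting material at 8.00 min, and the new flask differs from it in one charge, with twice the added ligand.

common to all: starting material 0.50 M; reagent 1.25 M; catalyst 25 mM

| flask | added ligand | remark |
|---|---|---|
| Thursday's | 32 mM | run made earlier |
| flask | 63 mM |  |

Thursday's run (percent of the starting material charged)

| time / min | target / % | starting material / % |
|---|---|---|
| 0.500 | 5.2 | 91.0 |
| 1.33 | 17.6 | 83.0 |
| 2.50 | 29.5 | 69.8 |
| 4.00 | 40.8 | 60.4 |
| 6.00 | 51.2 | 50.2 |
| 8.00 | 58.3 | 42.5 |

(standard deviation of a reading: 1 percentage point)

- the earlier runs were read with a standard deviation of 1 percentage point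
- no earlier run changes the charge of catalyst; that part of a forecast is a guess
- no earlier run changes the charge of added ligand; that part of a forecast is a guess
- no earlier run changes the charge of reagent; that part of a forecast is a guess

- factor on the rate of making target when 50 % of the starting material are converted if reagent is charged twice over
- factor on the rate when 50 % of the starting material are converted if catalyst is charged at 2.5 mM instead

My own reckoning takes one reagent per target and a rate proportional to [reagent], and no run tests either assumption. The quantity to carry is then the reagent left at the conversion looked at: the charge less what has reacted, 1.00 M. Doubling the charge adds a full 1.25 M to that leftover, so my factor is 2.25 and not 2, since the same 0.250 M is taken out of either charge. I make no reckoning of my own for the catalyst.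

The forecast gives 1.8 for the reagent, lower than my factor, and 0.08 for the catalyst, holding the reagent's order to be “anywhere from zero to one or slightly higher”.

The flask gives 3.48 for the reagent and 0.0721 for the catalyst.

    starting material + reagent + catalyst → catalyst + target (k = 0.0910 M⁻² s⁻¹)
    catalyst + added ligand ⇌ idle complex (K = 44.0 M⁻¹, k = 0.0650 M⁻¹ s⁻¹)

The reagent factor of 3.48 is 1.55 times the 2.25 from the leftover. In this flask free catalyst falls from 61.3 % of its charge at 2.50 min to 34.2 % at 12.5 min, with 65.8 % then standing as idle complex, an off-cycle form, and 50 % conversion comes between those times, at 8.28 min. With a fraction 0.7 of the starting material converted, reached at 19.9 min, the reagent left is 0.900 M, which is 0.900 of 1.00 M. With the starting material at 0.600 of its amount at 50 %, the two leftovers give 0.540 of the rate, and the flask stands at 0.48.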